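**Plan**

- Numbering: heptanoid chain C1–C7 (C1/C2 = CH2CH2 on the saturated-side aryl, C3 = carbinol, C5=C6, C7 = diarylmethine); ring A primed (C1' acyl, C2' OH, C3' bears C7, C4' OH, C6' OMe). Target = 3S,5E,7R.
- Cuts: chalcone Cα=Cβ (Claisen–Schmidt); C3'–C7 by retro-[3,3] to an O2'–C5 aryl allyl ether; O2'–C5 (Mitsunobu); C5–OH from the enone; C3–C4 (aldol).
- Feature used: C3' of ring A carries the allylic carbon C7 ortho to the free 2'-OH, with C5=C6 β,γ to the ring. This is an o-(1-arylallyl)phenol, the retron of the ortho-Claisen; C1' is blocked by the acyl group, so C3' is the only open ortho position.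
- Effect: the remote C3/C7 (1,5) relationship becomes a C3/C5 1,3-diol problem. Forward order: aldol, silylation, CBS, Mitsunobu onto O2', [3,3] to C3', chalcone, deprotection; no ring is formed.
- Stereochemistry: C3 (S) from an Ipc2B aldol; C5 (S) from CBS reduction, inverted to R in the Mitsunobu step; C7 (R) and the 5E alkene from suprafacial 1,3-chirality transfer through a chair transition state.

Key step: step 9

Remark: 4-hydroxybenzalacetone, 3-(4-hydroxyphenyl)propan-1-ol, 2',4'-dihydroxy-6'-methoxyacetophenone and 4-(methoxymethoxy)benzaldehyde are taken as catalogue compounds. Stereodescriptors in compound names follow IUPAC chain numbering; the text uses the heptanoid numbering above.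

**Step 1**
Reactants: 1 (E)-4-(4-hydroxyphenyl)but-3-en-2-one
Product: 2 4-[(1E)-3-oxobut-1-en-1-yl]phenyl pivalate
Conditions: PivCl, Et3N, DMAP (cat.), CH2Cl2, 0 °C → rt
Reagents that add atoms: pivaloyl chloride CC(C)(C)C(=O)Cl
Why: DMAP-catalysed O-acylation masks the phenol as a base-cleavable, weakly donating pivalate, which later holds back ionisation of the cinnamylic C5–O bond.

**Step 2**
Reactants: 3 3-(4-hydroxyphenyl)propan-1-ol
Product: 4 4-(3-hydroxypropyl)phenyl pivalate
Conditions: PivCl (1.05 equiv), 1 M NaOH aq, Bu4NHSO4 (cat.), CH2Cl2, 0 °C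
Reagents that add atoms: pivaloyl chloride CC(C)(C)C(=O)Cl
Why: Schotten–Baumann acylation under phase transfer should acylate only the phenoxide and leave the primary alcohol free.

**Step 3**
Reactants: 4 4-(3-hydroxypropyl)phenyl pivalate
Product: 5 4-(3-oxopropyl)phenyl pivalate
Conditions: TEMPO (10 mol %), PhI(OAc)2, CH2Cl2, rt
Reagents that add atoms: none
Why: TEMPO/oxoammonium oxidation stops at the aldehyde and does not touch the aryl ester.

**Step 4**
Reactants: 2 4-[(1E)-3-oxobut-1-en-1-yl]phenyl pivalate; 5 4-(3-oxopropyl)phenyl pivalate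
Product: 8 (1E,5S)-5-hydroxy-1,7-bis[4-(pivaloyloxy)phenyl]hept-1-en-3-one, via enol borinate 6 (not isolated), via boron aldolate 7 (not isolated)
Conditions: (−)-Ipc2BCl, Et3N, Et2O, 0 °C; then 5, −78 → −20 °C; H2O2, pH 7 buffer, MeOH, 0 °C
Reagents that add atoms: none
Why: Paterson boron aldol, in which the (−)-Ipc2B enolate of the methyl ketone is expected to add to the re face of the aldehyde through a boat-like cyclic transition state and set heptanoid C3 as S; any 3R material becomes a separable diastereomer after step 6.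

**Step 5**
Reactants: 8 (1E,5S)-5-hydroxy-1,7-bis[4-(pivaloyloxy)phenyl]hept-1-en-3-one
Product: 9 (1E,5S)-5-[(tert-butyldimethylsilyl)oxy]-1,7-bis[4-(pivaloyloxy)phenyl]hept-1-en-3-one
Conditions: TBSOTf, 2,6-lutidine, CH2Cl2, −78 °C
Reagents that add atoms: tert-butyldimethylsilyl triflate CC(C)(C)[Si](C)(C)OS(=O)(=O)C(F)(F)F
Why: Low-temperature silyl triflate silylation protects O3 without β-elimination, blocks oxa-Michael closure to the tetrahydropyranone and differentiates O3 from the future O5.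

**Step 6**
Reactants: 9 (1E,5S)-5-[(tert-butyldimethylsilyl)oxy]-1,7-bis[4-(pivaloyloxy)phenyl]hept-1-en-3-one
Product: 10 (1E,3S,5S)-5-[(tert-butyldimethylsilyl)oxy]-1,7-bis[4-(pivaloyloxy)phenyl]hept-1-en-3-ol
Conditions: (R)-Me-CBS (20 mol %), catecholborane, toluene, −78 °C
Reagents that add atoms: none
Why: Corey–Bakshi–Shibata 1,2-reduction in which the styryl group acts as the large substituent, so the (R)-oxazaborolidine should give the heptanoid 5S allylic alcohol (3,5-syn) by reagent control.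

**Step 7**
Reactants: 11 1-(2,4-dihydroxy-6-methoxyphenyl)ethan-1-one
Product: 12 1-[2-hydroxy-6-methoxy-4-(methoxymethoxy)phenyl]ethan-1-one
Conditions: MOMCl (1.1 equiv), iPr2NEt, CH2Cl2, 0 °C
Reagents that add atoms: chloromethyl methyl ether COCCl
Why: O-alkylation should take place only at the non-chelated 4'-OH, because the 2'-OH is hydrogen-bonded to the acetyl group and stays free for step 8.

**Step 8**
Reactants: 10 (1E,3S,5S)-5-[(tert-butyldimethylsilyl)oxy]-1,7-bis[4-(pivaloyloxy)phenyl]hept-1-en-3-ol; 12 1-[2-hydroxy-6-methoxy-4-(methoxymethoxy)phenyl]ethan-1-one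
Product: 13 1-[2-({(1E,3R,5S)-5-[(tert-butyldimethylsilyl)oxy]-1,7-bis[4-(pivaloyloxy)phenyl]hept-1-en-3-yl}oxy)-6-methoxy-4-(methoxymethoxy)phenyl]ethan-1-one
Conditions: PPh3, DIAD, toluene, 0 °C → rt
Reagents that add atoms: none
Why: Mitsunobu etherification, in which SN2 displacement of the alkoxyphosphonium by the 2'-phenoxide inverts heptanoid C5 (S → R) to give the 3,5-anti aryl allyl ether; the electron-poor pivalate on the styryl ring disfavours SN1 and SN2′ leakage.

**Step 9**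
Reactants: 13 the 2'-O-[(3R)-hept-1-en-3-yl] aryl ether from step 8
Product: 15 1-[2-hydroxy-6-methoxy-4-(methoxymethoxy)-3-{(1R,2E,5S)-5-[(tert-butyldimethylsilyl)oxy]-1,7-bis[4-(pivaloyloxy)phenyl]hept-2-en-1-yl}phenyl]ethan-1-one, via ortho-dienone 14 (not isolated)
Conditions: PhNEt2 (degassed, 0.05 M), 170 °C, sealed tube
Reagents that add atoms: none
Why: Aromatic (ortho) Claisen rearrangement, a concerted suprafacial [3,3] shift in which the O2'–C5 bond breaks while C3'–C7 forms on the same face of the allyl unit, giving dienone 14, which should enolise at once to the acetyl-chelated 2'-phenol. The closest known reactions are the thermal ortho-Claisen of enantioenriched secondary (E)-allyl aryl ethers with 1,3-chirality transfer, of cinnamyl aryl ethers to o-(1-arylallyl)phenols, and of MOM-protected phloroacetophenone allyl ethers. No ring is closed; the only cyclic element is the six-membered chair transition state. C7 is controlled by C5: with the C4 chain pseudo-equatorial, the (5R,6E)-ether can only deliver 7R together with a new 5E double bond, so the 3,5-anti ether becomes the 3S,7R relationship of the target. Regioselectivity is secured by the substrate, since C1' carries the acetyl group and C3'–H is the only ortho position that can re-aromatise. The step needs the concerted path to outrun C5–O heterolysis, which is why the styryl ring carries an electron-poor pivalate instead of an ether and the medium is a non-ionising amine.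

**Step 10**
Reactants: 15 the 3'-C-alkylated acetophenone from step 9; 16 4-(methoxymethoxy)benzaldehyde
Product: 18 (2E)-1-[2-hydroxy-3-{(1R,2E,5S)-5-[(tert-butyldimethylsilyl)oxy]-1,7-bis(4-hydroxyphenyl)hept-2-en-1-yl}-6-methoxy-4-(methoxymethoxy)phenyl]-3-[4-(methoxymethoxy)phenyl]prop-2-en-1-one, via bisphenol ketone 17 (not isolated)
Conditions: KOH (50 % aq, excess), EtOH, 0 °C → rt; then 16 (3 equiv), rt; cold 1 M HCl to pH 5
Reagents that add atoms: none
Why: Hydroxide first saponifies both aryl pivalates, then Claisen–Schmidt condensation (aldol addition, E1cB dehydration) should give the E-chalcone as its chelated 2'-phenoxide; MOM and TBS ethers are inert to base, and the conditions are those used for 3'-alkyl-2'-hydroxy-4'-MOM-6'-methoxyacetophenones of the prenylchalcone class.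

**Step 11**
Reactants: 18 the bis-MOM, mono-TBS chalcone from step 10
Product: 19 epicalyxin B, (2E)-1-[2,4-dihydroxy-3-{(1R,2E,5S)-5-hydroxy-1,7-bis(4-hydroxyphenyl)hept-2-en-1-yl}-6-methoxyphenyl]-3-(4-hydroxyphenyl)prop-2-en-1-one
Conditions: HCl (1.25 M in MeOH), rt
Reagents that add atoms: none
Why: Acid-catalysed acetal exchange removes both aryl MOM ethers and methanolysis cleaves the secondary TBS ether; mild methanolic acid at room temperature is the end-game used for 3'-prenylated 2',4'-dihydroxy-6'-methoxychalcones and should leave the chalcone, C7 and the homoallylic alcohol unchanged.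

**Compound list**

1 | (E)-4-(4-hydroxyphenyl)but-3-en-2-one | CC(=O)/C=C/c1ccc(O)cc1 | starting material
2 | 4-[(1E)-3-oxobut-1-en-1-yl]phenyl pivalate | CC(=O)/C=C/c1ccc(OC(=O)C(C)(C)C)cc1 | intermediate
3 | 3-(4-hydroxyphenyl)propan-1-ol | OCCCc1ccc(O)cc1 | starting material
4 | 4-(3-hydroxypropyl)phenyl pivalate | OCCCc1ccc(OC(=O)C(C)(C)C)cc1 | intermediate
5 | 4-(3-oxopropyl)phenyl pivalate | O=CCCc1ccc(OC(=O)C(C)(C)C)cc1 | intermediate
6 | diisopinocampheylboron dienolate of 2 (Ipc = (1R,2S,3R,5R)-isopinocampheyl) | C=C(OB([C@@H]1C[C@@H]2C[C@H]([C@H]1C)C2(C)C)[C@@H]1C[C@@H]2C[C@H]([C@H]1C)C2(C)C)/C=C/c1ccc(OC(=O)C(C)(C)C)cc1 | intermediate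
7 | O-diisopinocampheylboryl aldolate of 8 | O=C(/C=C/c1ccc(OC(=O)C(C)(C)C)cc1)C[C@@H](OB([C@@H]1C[C@@H]2C[C@H]([C@H]1C)C2(C)C)[C@@H]1C[C@@H]2C[C@H]([C@H]1C)C2(C)C)CCc1ccc(OC(=O)C(C)(C)C)cc1 | intermediate
8 | (1E,5S)-5-hydroxy-1,7-bis[4-(pivaloyloxy)phenyl]hept-1-en-3-one | O=C(/C=C/c1ccc(OC(=O)C(C)(C)C)cc1)C[C@@H](O)CCc1ccc(OC(=O)C(C)(C)C)cc1 | intermediate
9 | (1E,5S)-5-[(tert-butyldimethylsilyl)oxy]-1,7-bis[4-(pivaloyloxy)phenyl]hept-1-en-3-one | O=C(/C=C/c1ccc(OC(=O)C(C)(C)C)cc1)C[C@@H](O[Si](C)(C)C(C)(C)C)CCc1ccc(OC(=O)C(C)(C)C)cc1 | intermediate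
10 | (1E,3S,5S)-5-[(tert-butyldimethylsilyl)oxy]-1,7-bis[4-(pivaloyloxy)phenyl]hept-1-en-3-ol | O[C@H](/C=C/c1ccc(OC(=O)C(C)(C)C)cc1)C[C@@H](O[Si](C)(C)C(C)(C)C)CCc1ccc(OC(=O)C(C)(C)C)cc1 | intermediate
11 | 1-(2,4-dihydroxy-6-methoxyphenyl)ethan-1-one | COc1cc(O)cc(O)c1C(C)=O | starting material
12 | 1-[2-hydroxy-6-methoxy-4-(methoxymethoxy)phenyl]ethan-1-one | COCOc1cc(O)c(C(C)=O)c(OC)c1 | intermediate
13 | 1-[2-({(1E,3R,5S)-5-[(tert-butyldimethylsilyl)oxy]-1,7-bis[4-(pivaloyloxy)phenyl]hept-1-en-3-yl}oxy)-6-methoxy-4-(methoxymethoxy)phenyl]ethan-1-one | COc1cc(OCOC)cc(O[C@@H](/C=C/c2ccc(OC(=O)C(C)(C)C)cc2)C[C@@H](O[Si](C)(C)C(C)(C)C)CCc2ccc(OC(=O)C(C)(C)C)cc2)c1C(C)=O | intermediate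
14 | 2-acetyl-3-methoxy-5-(methoxymethoxy)-6-{(2E)-5-[(tert-butyldimethylsilyl)oxy]-1,7-bis[4-(pivaloyloxy)phenyl]hept-2-en-1-yl}cyclohexa-2,4-dien-1-one (side-chain centres as in 15; ring sp3 carbon transient, not specified) | COC1=C(C(C)=O)C(=O)C([C@H](/C=C/C[C@@H](O[Si](C)(C)C(C)(C)C)CCc2ccc(OC(=O)C(C)(C)C)cc2)c2ccc(OC(=O)C(C)(C)C)cc2)C(OCOC)=C1 | intermediate
15 | 1-[2-hydroxy-6-methoxy-4-(methoxymethoxy)-3-{(1R,2E,5S)-5-[(tert-butyldimethylsilyl)oxy]-1,7-bis[4-(pivaloyloxy)phenyl]hept-2-en-1-yl}phenyl]ethan-1-one | COc1cc(OCOC)c([C@H](/C=C/C[C@@H](O[Si](C)(C)C(C)(C)C)CCc2ccc(OC(=O)C(C)(C)C)cc2)c2ccc(OC(=O)C(C)(C)C)cc2)c(O)c1C(C)=O | intermediate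
16 | 4-(methoxymethoxy)benzaldehyde | COCOc1ccc(C=O)cc1 | starting material
17 | 1-[2-hydroxy-3-{(1R,2E,5S)-5-[(tert-butyldimethylsilyl)oxy]-1,7-bis(4-hydroxyphenyl)hept-2-en-1-yl}-6-methoxy-4-(methoxymethoxy)phenyl]ethan-1-one | COc1cc(OCOC)c([C@H](/C=C/C[C@@H](O[Si](C)(C)C(C)(C)C)CCc2ccc(O)cc2)c2ccc(O)cc2)c(O)c1C(C)=O | intermediate
18 | (2E)-1-[2-hydroxy-3-{(1R,2E,5S)-5-[(tert-butyldimethylsilyl)oxy]-1,7-bis(4-hydroxyphenyl)hept-2-en-1-yl}-6-methoxy-4-(methoxymethoxy)phenyl]-3-[4-(methoxymethoxy)phenyl]prop-2-en-1-one | COc1cc(OCOC)c([C@H](/C=C/C[C@@H](O[Si](C)(C)C(C)(C)C)CCc2ccc(O)cc2)c2ccc(O)cc2)c(O)c1C(=O)/C=C/c1ccc(OCOC)cc1 | intermediate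
19 | epicalyxin B | COc1cc(O)c([C@H](/C=C/C[C@@H](O)CCc2ccc(O)cc2)c2ccc(O)cc2)c(O)c1C(=O)/C=C/c1ccc(O)cc1 | target

**Step count and risks**

Total step count: 11. Longest linear sequence: 9 steps (steps 2–6 and 8–11, from 3 to 19).

Steps most likely to fail:

1. Step 9 (key step). The risk is heterolysis of the cinnamylic C5–O bond competing with the concerted shift; ion-pair recombination and [1,3]-migration would erode the 1,3-chirality transfer and the E-selectivity. The fallback gives up stereocontrol at C7 and joins the halves by olefin metathesis. It sets out from 12 and comes back at 15.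
   - Commercial 4-hydroxycinnamyl alcohol would be pivaloylated at the phenol under the conditions of step 2 to give 4-[(1E)-3-hydroxyprop-1-en-1-yl]phenyl pivalate F1.
   - F1 would be coupled to 12 (PPh3, DIAD) to give the primary cinnamyl aryl ether F2.
   - Heating F2 (PhNEt2, 190 °C) would give by ortho-Claisen rearrangement, with no stereochemical information to lose, the racemic 3'-(1-arylprop-2-enyl) ketone F3.
   - Separately, 5 would be allylated with (+)-B-allyldiisopinocampheylborane (Brown allylboration, re-face attack) to 4-[(3S)-3-hydroxyhex-5-en-1-yl]phenyl pivalate F4 and silylated (TBSOTf, 2,6-lutidine) to its TBS ether F5.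
   - Cross-metathesis of F3 with excess F5 (Hoveyda–Grubbs II, CH2Cl2, 40 °C) should give the E-alkene as 15 together with its C7 epimer F6. These are diastereomers because C3 is fixed and would be separated by preparative HPLC.

2. Step 8. The risk is E2 elimination of the activated allylic alcohol to the aryl diene, or SN2′/SN1 leakage that erodes inversion at C5, aggravated by the low nucleophilicity of the chelated 2'-phenol. The fallback forms the same C–O bond through a π-allyl palladium intermediate with net retention. It sets out from 9 and comes back at 13.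
   - Reduction of 9 with (S)-Me-CBS/catecholborane would give the C5-epimeric alcohol (1E,3R,5S)-5-[(tert-butyldimethylsilyl)oxy]-1,7-bis[4-(pivaloyloxy)phenyl]hept-1-en-3-ol F7.
   - Methyl chloroformate/pyridine would convert F7 into the allylic methyl carbonate F8.
   - Pd2(dba)3/dppf with 12 in THF at rt should ionise F8 with inversion and let the phenoxide attack the allyl terminus remote from the aryl group with a second inversion, giving the (5R)-ether 13 with the styrene retained.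

3. Step 4. The risk is modest π-facial discrimination in the boat-like transition state of a methyl ketone boron enolate, the known weak point of this reaction class, leaving too much 3R material to purge after step 6. The fallback sets C3 by allylboration instead. It sets out from 5 and comes back at 9.
   - 5 would be converted into the (S)-homoallylic silyl ether F5 via F4, as described under the fallback to step 9.
   - Tsuji–Wacker oxidation (PdCl2, CuCl, O2, DMF/H2O) would give 4-[(3S)-3-[(tert-butyldimethylsilyl)oxy]-5-oxohexyl]phenyl pivalate F9.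
   - The kinetic lithium enolate of F9 (LDA, THF, −78 °C) would be added to 4-formylphenyl pivalate F10 (from 4-hydroxybenzaldehyde and PivCl) to give the β-hydroxy ketone F11.
   - Mesylation–elimination of F11 (MsCl, Et3N, then DBU) should deliver the E-enone 9.

**Further compounds**

F1 | step 9 | 4-[(1E)-3-hydroxyprop-1-en-1-yl]phenyl pivalate | OC/C=C/c1ccc(OC(=O)C(C)(C)C)cc1
F2 | step 9 | 1-[2-methoxy-4-(methoxymethoxy)-6-({(2E)-3-[4-(pivaloyloxy)phenyl]prop-2-en-1-yl}oxy)phenyl]ethan-1-one | COc1cc(OCOC)cc(OC/C=C/c2ccc(OC(=O)C(C)(C)C)cc2)c1C(C)=O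
F3 | step 9 | rac-1-[2-hydroxy-6-methoxy-4-(methoxymethoxy)-3-{1-[4-(pivaloyloxy)phenyl]prop-2-en-1-yl}phenyl]ethan-1-one | COc1cc(OCOC)c(C(C=C)c2ccc(OC(=O)C(C)(C)C)cc2)c(O)c1C(C)=O
F4 | step 9 | 4-[(3S)-3-hydroxyhex-5-en-1-yl]phenyl pivalate | C=CC[C@@H](O)CCc1ccc(OC(=O)C(C)(C)C)cc1
F5 | step 9 | 4-[(3S)-3-[(tert-butyldimethylsilyl)oxy]hex-5-en-1-yl]phenyl pivalate | C=CC[C@@H](O[Si](C)(C)C(C)(C)C)CCc1ccc(OC(=O)C(C)(C)C)cc1
F6 | step 9 | C7 epimer of 15, 1-[2-hydroxy-6-methoxy-4-(methoxymethoxy)-3-{(1S,2E,5S)-5-[(tert-butyldimethylsilyl)oxy]-1,7-bis[4-(pivaloyloxy)phenyl]hept-2-en-1-yl}phenyl]ethan-1-one | COc1cc(OCOC)c([C@@H](/C=C/C[C@@H](O[Si](C)(C)C(C)(C)C)CCc2ccc(OC(=O)C(C)(C)C)cc2)c2ccc(OC(=O)C(C)(C)C)cc2)c(O)c1C(C)=O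
F7 | step 8 | (1E,3R,5S)-5-[(tert-butyldimethylsilyl)oxy]-1,7-bis[4-(pivaloyloxy)phenyl]hept-1-en-3-ol | O[C@@H](/C=C/c1ccc(OC(=O)C(C)(C)C)cc1)C[C@@H](O[Si](C)(C)C(C)(C)C)CCc1ccc(OC(=O)C(C)(C)C)cc1
F8 | step 8 | (1E,3R,5S)-5-[(tert-butyldimethylsilyl)oxy]-1,7-bis[4-(pivaloyloxy)phenyl]hept-1-en-3-yl methyl carbonate | COC(=O)O[C@@H](/C=C/c1ccc(OC(=O)C(C)(C)C)cc1)C[C@@H](O[Si](C)(C)C(C)(C)C)CCc1ccc(OC(=O)C(C)(C)C)cc1
F9 | step 4 | 4-[(3S)-3-[(tert-butyldimethylsilyl)oxy]-5-oxohexyl]phenyl pivalate | CC(=O)C[C@@H](O[Si](C)(C)C(C)(C)C)CCc1ccc(OC(=O)C(C)(C)C)cc1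
F10 | step 4 | 4-formylphenyl pivalate | CC(C)(C)C(=O)Oc1ccc(C=O)cc1
F11 | step 4 | (5S)-5-[(tert-butyldimethylsilyl)oxy]-1-hydroxy-1,7-bis[4-(pivaloyloxy)phenyl]heptan-3-one (C1 epimers) | CC(C)(C)C(=O)Oc1ccc(C(O)CC(=O)C[C@@H](O[Si](C)(C)C(C)(C)C)CCc2ccc(OC(=O)C(C)(C)C)cc2)cc1
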